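1. In the west flask Z was charged at 0.300 M, more than the 0.200 M of G and E together, so G and E are the limiting reagent and I kept the books on them.

all flasks: G 0.10 M; E 0.10 M

|  | Z | X | remark |
|---|---|---|---|
| west | 0.30 M | 5 mM | the very flask that is asked about, followed so far |
| flask | 0.300 M | 5.0 mM |  |

west run (percent of the G and E together charged)

| time / s | L / % | G / % |
|---|---|---|
| 10.0 | 2.2 | 48.5 |
| 15.0 | 4.1 | 45.5 |
| 25.0 | 10.0 | 40.4 |
| 40.0 | 20.1 | 29.4 |
| 50.0 | 27.0 | 23.1 |

(each reading ± 0.3 percentage points)

- Q is single-handed; G and E are mirror images of each other, charged as a racemate, each of them at the stated concentration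
- steps under discussion: X -> Q; Z + Q + E -> Q + J; Z + Q + G -> Q + L
- no earlier run changes the charge of Z; that part of a forecast is a guess
- no earlier run changes the charge of X; that part of a forecast is a guess

* factor on the rate of making L when 50 % of the G and E together are converted if Z is charged twice over
* factor on the rate when 50 % of the G and E together are converted if X is charged at 1.0 mM instead

2. First entry: in the west run, each G that left became L, since G and L summed to 50.1 % at 50.0 s against 50.0 % charged as G, and by the steps each took one Z with it.

3. Second entry: E has no column, but by its step each E goes to J and also takes one Z.

4. Closing the books at the mark of 50 %, I set [Z] there to 0.200 M, the Z balance: the charge of Z less one Z per G or E converted. With Z charged twice over, the balance is 0.500 M, a factor of 2.50.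

5. The west rate of making L rose 1.82 times from the first pair of readings to the last while G fell, so I took [Q] as growing in proportion to [X] and the time. Equal conversion then asks for equal [X][Z] times the time squared. Taking the rate at the mark as proportional to [G][Z][Q], with [G] equal at equal conversion and the mean [Z] of each run, I reckoned 1.69 for doubled Z and 0.447 for the lower X.

6. The forecast gave 1.65 and 0.44, holding that “Q is still forming slowly from X”; my first figure stood above its own, my second just above.

The flask gave 1.74 and 0.374, the second below the forecast.

    X → Q (k = 0.00590 s⁻¹)
    Z + Q + E → Q + J (k = 18.0 M⁻² s⁻¹)
    Z + Q + G → Q + L (k = 89.0 M⁻² s⁻¹)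

X passed into Q through the west flask, Q standing at 10.1 % of the catalyst charged at 0.300 min and 41.2 % at 1.50 min, while G went to L and E to J, and at 1.20 min the flask crossed the mark with [Z] at 0.200 M and L forming at 0.0454 M min⁻¹. In the flask with Z charged twice over, [Z] at the mark was 0.500 M, 2.50 times the west value, while L formed 1.74 times as fast, which left a factor of 0.696 on [Q].

The earlier runs and the new flask are simulated with constants of no real substance; noise was put on by code.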